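## Retrosynthetic overview

1. Feature used: in the 14-membered carbocycle, C10 and C11 are neighbouring unbranched ring carbons, and the C11 ketone is bonded to the tertiary carbinol C12. C10H2–C11(=O) is therefore treated as a hydrated ring alkyne whose hydration site is fixed by the C12 hydroxyl.
2. Target 42 ⇐ oxidation and esterification of the C17 allylic alcohol, and OH-directed trans-hydrostannation with C–Sn oxidation ⇐ cycloalkyne 34 ⇐ ring-closing alkyne metathesis (C10≡C11) of the methyl-capped diyne 33.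
3. 33 ⇐ C5–C6 bond: alkylation of enyne sulfone 30 (from prenyl bromide and propynyl Grignard) with epoxy iodide 23, then Pd/hydride desulfonylation.
4. 23 ⇐ (S)-limonene. C1 comes from the chiral pool and the ring olefin is cleaved to the C3 and C12 carbonyls. C12 is set by HWE, Sharpless epoxidation and epoxy chloride → alkynol elimination; C3/C4 by Still–Gennari olefination and Sharpless epoxidation.
5. Ring order: the oxirane (C3–C4–O, step 12) first, the 14-membered carbocycle (step 20) second.

Key step: step 20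

## Remarks

- **Numbering.** Cembrane locants of the target are used throughout. C1 is the ring CH bearing C15(=C16H2)–C17; C3/C4 is the oxirane; C7=C8 is the olefin; C11 is the ketone; C12 is the carbinol. C10' is the extra alkyne carbon that leaves in 2-butyne.
- **Assumption.** (S)-(−)-limonene of high enantiomeric purity is used, because C1 is carried through unchanged.
- **C12.** Methyl versus primary-alkyl discrimination in a direct asymmetric propynylation of the ketone is not dependable. C12 is therefore set by Sharpless epoxidation.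
- **Order of events.** The ketone is elaborated while C3 is masked as an acetal.
- **Protecting group.** C17–OH is carried as its TBDPS ether so that it survives steps 3 and 9.

## Route

Step 1
Reactants: 1 (S)-(−)-limonene
Product: 4 (S)-limonen-10-ol, via 10-lithiolimonene 2 (not isolated), via dimethyl allylboronate 3 (not isolated)
Conditions: n-BuLi, TMEDA, hexane, rt; B(OMe)3, THF, −78 °C → rt; H2O2, aq NaOH, 0 °C
Reagents that add atoms: hydrogen peroxide OO; trimethyl borate COB(OC)OC (stays only in 3); n-butyllithium [Li]CCCC (lithium only in 2)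
Why: Allylic metalation with n-BuLi·TMEDA removes a proton of the isopropenyl methyl group to give a symmetrical 2-substituted allyl anion, and borylation/oxidation turns C–Li into C–OH; C1 is not part of the anion and keeps its configuration.

Step 2
Reactants: 4 (S)-limonen-10-ol
Product: 5 TBDPS ether of 4
Conditions: TBDPSCl, imidazole, DMF, rt
Reagents that add atoms: tert-butyl(chloro)diphenylsilane CC(C)(C)[Si](Cl)(c1ccccc1)c1ccccc1
Why: Standard silylation of a primary alcohol, giving an ether robust enough for the mild acid of step 3, the bases of steps 4–18 and the silyl triflate of step 9.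

Step 3
Reactants: 5 TBDPS ether of 4
Product: 7 keto acetal (5S)-7,7-dimethoxy-5-[3-(TBDPS-oxy)prop-1-en-2-yl]heptan-2-one, via keto aldehyde 6 (not isolated)
Conditions: O3, CH2Cl2–MeOH, Sudan III, −78 °C; Me2S; then HC(OMe)3, PPTS (cat.), 0 °C → rt
Reagents that add atoms: ozone [O-][O+]=O; trimethyl orthoformate COC(OC)OC
Why: In this chemoselective ozonolysis the electron-rich trisubstituted ring olefin reacts well before the 1,1-disubstituted olefin, which is deactivated by its allylic silyloxy group, and under mild acid only the aldehyde (C3) and not the methyl ketone (C12) should be acetalised.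

Step 4
Reactants: 7 keto acetal; 8 triethyl phosphonoacetate
Product: 10 ethyl (2E,6S)-8,8-dimethoxy-3-methyl-6-[3-(TBDPS-oxy)prop-1-en-2-yl]oct-2-enoate, via sodium phosphonate 9 (not isolated)
Conditions: NaH, THF, 0 °C → rt
Reagents that add atoms: sodium hydride [Na+].[H-] (sodium only in 9)
Why: Horner–Wadsworth–Emmons olefination of a methyl ketone should favour the E enoate (chain trans to the ester); the minor Z isomer is to be removed by chromatography here or at 11, so that step 6 starts from geometrically pure material.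

Step 5
Reactants: 10 E-enoate
Product: 11 (2E,6S)-allylic alcohol (C10'H2OH–C11H=C12)
Conditions: DIBAL-H, CH2Cl2, −78 °C; Rochelle salt
Reagents that add atoms: none
Why: DIBAL-H gives 1,2-reduction of the enoate to the allylic alcohol, and the acetal, silyl ether and olefins are inert.

Step 6
Reactants: 11 E-allylic alcohol
Product: 12 (1S,11S,12S)-epoxy alcohol
Conditions: Ti(OiPr)4 (10 mol %), L-(+)-DET (12 mol %), t-BuOOH, 4 Å MS, CH2Cl2, −20 °C
Reagents that add atoms: tert-butyl hydroperoxide CC(C)(C)OO
Why: Sharpless asymmetric epoxidation of an (E)-3-methyl-2-alken-1-ol (geraniol-type, the best substrate class) with L-(+)-tartrate delivers oxygen to the face that gives the (2S,3S)-epoxy alcohol, which sets C12 as S under reagent control; only the olefin carrying the free allylic OH reacts.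

Step 7
Reactants: 12 epoxy alcohol
Product: 13 epoxy chloride (same spatial arrangement; C11 becomes R by CIP)
Conditions: PPh3, CCl4, NaHCO3, reflux
Reagents that add atoms: carbon tetrachloride ClC(Cl)(Cl)Cl
Why: The Appel reaction replaces the primary OH by Cl under buffered, essentially neutral conditions without touching the oxirane or the acetal.

Step 8
Reactants: 13 epoxy chloride
Product: 15 (4S,7S)-9,9-dimethoxy-4-methyl-7-[3-(TBDPS-oxy)prop-1-en-2-yl]non-2-yn-4-ol, via dilithio alkynyl alkoxide 14 (not isolated)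
Conditions: n-BuLi (3.3 equiv), THF, −78 → −30 °C; then MeI, DMPU, −78 → 0 °C
Reagents that add atoms: iodomethane CI; n-butyllithium [Li]CCCC (lithium only in 14)
Why: Base-induced eliminative opening of a 2,3-epoxy chloride (oxirane opening to the chlorovinyl alkoxide, then dehydrochlorination) gives the propargylic alkoxide/acetylide dianion, which is methylated on carbon; the C12–O bond is never broken, so C12 stays S.

Step 9
Reactants: 15 propargylic alcohol acetal
Product: 17 (3S,6S)-6-methyl-3-[3-(TBDPS-oxy)prop-1-en-2-yl]-6-(triethylsilyloxy)non-7-ynal, via lutidinium salt 16 (not isolated)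
Conditions: TESOTf (3.5 equiv), 2,6-lutidine (5 equiv), CH2Cl2, 0 °C; then H2O
Reagents that add atoms: triethylsilyl triflate CC[Si](CC)(CC)OS(=O)(=O)C(F)(F)F; water O; 2,6-lutidine Cc1cccc(C)n1 (stays only in 16)
Why: TESOTf/lutidine silylates the tertiary alcohol and, in the known silyl triflate/lutidine acetal cleavage, converts the aldehyde acetal into an N-(α-methoxyalkyl)lutidinium salt that water hydrolyses to the aldehyde under non-acidic conditions, so both silyl ethers survive.

Step 10
Reactants: 17 aldehyde; 18 ethyl 2-[bis(2,2,2-trifluoroethoxy)phosphoryl]propanoate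
Product: 20 ethyl (2Z,5S,8S)-2,8-dimethyl-5-[3-(TBDPS-oxy)prop-1-en-2-yl]-8-(triethylsilyloxy)undec-2-en-9-ynoate, via potassium phosphonate 19 (not isolated)
Conditions: KHMDS, 18-crown-6, THF, −78 °C
Reagents that add atoms: potassium hexamethyldisilazide [K+].C[Si](C)(C)[N-][Si](C)(C)C (potassium only in 19)
Why: In the Still–Gennari olefination, fast irreversible collapse of the kinetic adduct of the electron-poor phosphonate places the ester (C5) cis to C2, which is the Z-C3=C4 geometry required for the cis relation of C2 and C5 on the oxirane.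

Step 11
Reactants: 20 Z-enoate
Product: 21 (2Z,5S,8S)-allylic alcohol (C5H2OH–C4(CH3)=C3H)
Conditions: DIBAL-H, CH2Cl2, −78 °C; Rochelle salt
Reagents that add atoms: none
Why: DIBAL-H gives 1,2-reduction of the enoate with retention of the Z geometry, and the alkyne and silyl ethers are inert.

Step 12
Reactants: 21 Z-allylic alcohol
Product: 22 (1S,3R,4S,12S)-epoxy alcohol
Conditions: Ti(OiPr)4 (0.3 equiv), L-(+)-DET (0.36 equiv), t-BuOOH, 4 Å MS, CH2Cl2, −20 °C
Reagents that add atoms: tert-butyl hydroperoxide CC(C)(C)OO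
Why: Sharpless asymmetric epoxidation with L-(+)-tartrate gives the (2S,3R)-epoxy alcohol of a Z-allylic alcohol, that is 4S,3R; syn oxygen transfer to the Z olefin fixes the cis relation of C2 and C5, and the remote C1 centre should have little influence.

Step 13
Reactants: 22 epoxy alcohol
Product: 23 epoxy iodide (same spatial arrangement; C4 becomes R by CIP)
Conditions: I2, PPh3, imidazole, THF, 0 °C
Reagents that add atoms: iodine II
Why: Appel-type iodination of the primary epoxy alcohol under imidazole buffering leaves the oxirane, the tertiary TES ether and the alkyne unchanged.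

Step 14
Reactants: 24 prenyl bromide
Product: 25 prenyl phenyl sulfone
Conditions: PhSO2Na, DMF, rt
Reagents that add atoms: sodium benzenesulfinate [Na+].[O-]S(=O)c1ccccc1
Why: SN2 S-alkylation of the sulfinate at the primary allylic carbon.

Step 15
Reactants: 25 prenyl phenyl sulfone
Product: 26 (E)-2-methyl-4-(phenylsulfonyl)but-2-en-1-ol
Conditions: SeO2 (cat.), t-BuOOH, CH2Cl2, rt; NaBH4, MeOH, 0 °C on the crude (returns any enal)
Reagents that add atoms: tert-butyl hydroperoxide CC(C)(C)OO
Why: Riley-type allylic oxidation (ene reaction, then [2,3]-shift) hydroxylates the methyl group trans to the chain, which sets the E geometry of C7=C8.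

Step 16
Reactants: 26 hydroxy sulfone
Product: 27 (E)-(4-bromo-3-methylbut-2-en-1-yl) phenyl sulfone
Conditions: CBr4, PPh3, CH2Cl2, 0 °C
Reagents that add atoms: carbon tetrabromide BrC(Br)(Br)Br
Why: Appel bromination is neutral, so base-induced 1,4-elimination of HBr through the acidic sulfone position is avoided.

Step 17
Reactants: 27 bromo sulfone; 28 1-propynylmagnesium bromide
Product: 30 (E)-(3-methylhept-2-en-5-yn-1-yl) phenyl sulfone, via 1-propynylcopper 29 (not isolated)
Conditions: 28, CuBr·SMe2 (slight excess over 28), THF, −20 → 0 °C; then 27, DMPU, rt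
Reagents that add atoms: copper(I) bromide–dimethyl sulfide Br[Cu].CSC (copper only in 29)
Why: Allylation of a preformed copper(I) acetylide couples at the primary terminus C9 to give the skipped enyne; with all Grignard reagent transmetalated, the non-basic acetylide should neither deprotonate the sulfone nor trigger 1,4-elimination.

Step 18
Reactants: 23 epoxy iodide; 30 enyne sulfone
Product: 32 C6-phenylsulfonyl seco diyne (C6 epimers), via lithiated sulfone 31 (not isolated)
Conditions: 30, n-BuLi, THF–DMPU, −78 °C; then 23, −78 → −20 °C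
Reagents that add atoms: n-butyllithium [Li]CCCC (lithium only in 31)
Why: α-Alkylation of an allyl sulfone carbanion forms C5–C6; the primary iodide next to the oxirane is displaced faster than the trisubstituted oxirane is opened, and the new C6 centre is of no consequence because it is erased in step 19.

Step 19
Reactants: 32 sulfone
Product: 33 seco diyne (1S,3R,4S,7E,12S) with C12–OTES and C17–OTBDPS
Conditions: PdCl2(dppp) (5 mol %), LiEt3BH (2 equiv), THF, −10 → 0 °C
Reagents that add atoms: none
Why: In this Pd-catalysed hydride desulfonylation, Pd(0) ionises the allylic sulfone and hydride attacks the less substituted π-allyl terminus C6, which keeps C7=C8 in place and E; with little excess hydride at or below 0 °C the trisubstituted oxirane and the internal alkynes should be spared.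

Step 20
Reactants: 33 seco diyne
Product: 34 14-membered cycloalkyne (C10≡C11; 1S,3R,4S,7E,12S)
Conditions: [(4-MeOC6H4)C≡Mo(OSiPh3)3] (10 mol %), powdered 5 Å MS, toluene (2 mM), rt → 60 °C
Reagents that add atoms: none
Why: The Mo≡C unit adds to the unhindered C10 alkyne in a [2+2] fashion to give a metallacyclobutadiene, cycloreversion leaves a substrate-bound alkylidyne, and this engages the C11 alkyne intramolecularly; every step is reversible, and the sieves absorb 2-butyne so that the equilibrium drains towards the ring. The closest known reaction type is ring-closing alkyne metathesis of bis(methyl-capped) diynes to 12–20-membered cycloalkynes with triarylsilanolate molybdenum alkylidynes. The 14-membered carbocycle is closed end to end by formation of the C10≡C11 bond, while the oxirane is already present and is only a spectator. No stereocentre is formed, and C1, C3, C4 and C12 are not touched. The step needs selectivity for triple over double bonds and for cyclisation over oligomerisation: alkylidynes do not react with C7=C8 or C15=C16, so the E olefin cannot scramble, and high dilution together with reversibility returns oligomers to the monomeric ring. The silanolate ligands temper the Lewis acidity enough for the oxirane, and silylation of the C12 oxygen prevents loss of the propargylic substituent from the intermediate alkylidyne.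

Step 21
Reactants: 34 cycloalkyne
Product: 35 cycloalkyne diol (C12–OH, C17–OH)
Conditions: TBAF (3 equiv), THF, 0 °C → rt
Reagents that add atoms: none
Why: Fluoride cleaves both silyl ethers and leaves the oxirane, olefins and alkyne unaffected.

Step 22
Reactants: 35 cycloalkyne diol
Product: 36 (10Z)-11-tributylstannyl alkene
Conditions: [Cp*RuCl]4 (2.5 mol %), Bu3SnH (1.1 equiv, slow addition), CH2Cl2, rt
Reagents that add atoms: tributyltin hydride CCCC[SnH](CCCC)CCCC
Why: In the hydroxyl-directed Ru-catalysed trans-hydrostannation, a hydrogen bond from the propargylic C12–OH to the Ru-bound chloride orients the alkyne so that tin goes to the proximal carbon C11 and hydrogen to C10 from the opposite face; olefins and the oxirane do not react, and C17–OH is too remote to compete.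

Step 23
Reactants: 36 alkenylstannane
Product: 39 C11 ketone C12 carbinol C17 alcohol, via enol acetate 37 (not isolated), via C12 acetate 38 (not isolated)
Conditions: Cu(OAc)2 (2.5 equiv), Et3N, DMSO, rt; then K2CO3, MeOH, 0 °C
Reagents that add atoms: copper(II) acetate [Cu+2].CC(=O)[O-].CC(=O)[O-]
Why: Chan–Lam-type oxidation of the C–Sn bond (Sn→Cu transmetalation, then C–O reductive elimination) places acetate on C11, O→O acyl shift to the neighbouring C12–OH releases the ketone, and mild methanolysis removes the acetate; C12 is not involved in any bond breaking.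

Step 24
Reactants: 39 hydroxy ketone alcohol
Product: 40 C17 enal
Conditions: Dess–Martin periodinane, NaHCO3, CH2Cl2, 0 °C → rt
Reagents that add atoms: none
Why: Dess–Martin oxidation acts on the only oxidisable (primary allylic) alcohol, because the tertiary C12–OH cannot react and the buffer protects the oxirane.

Step 25
Reactants: 40 enal
Product: 41 C17 acrylic acid
Conditions: NaClO2, NaH2PO4, 2-methyl-2-butene, t-BuOH–H2O, 0 °C → rt
Reagents that add atoms: sodium chlorite [Na+].[O-]Cl=O
Why: Pinnick oxidation converts 2-substituted acroleins into acrylic acids, and the scavenger removes HOCl before it can attack C7=C8.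

Step 26
Reactants: 41 acrylic acid
Product: 42 target CNP0154954.4 (1S,3R,4S,7E,12S)
Conditions: TMSCHN2, toluene–MeOH, 0 °C
Reagents that add atoms: (trimethylsilyl)diazomethane C[Si](C)(C)C=[N+]=[N-]
Why: O-methylation of the carboxylic acid under neutral conditions avoids conjugate addition to the acrylate, α-ketol rearrangement and oxirane opening.

## Compound list

1 | (S)-(−)-limonene | CC1=CC[C@H](CC1)C(C)=C | starting material
2 | 10-lithiolimonene (allyllithium, TMEDA solvate) | CC1=CC[C@H](CC1)C(=C)C[Li] | intermediate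
3 | dimethyl [(S)-limonen-10-yl]boronate | CC1=CC[C@H](CC1)C(=C)CB(OC)OC | intermediate
4 | (S)-limonen-10-ol, 2-[(1S)-4-methylcyclohex-3-en-1-yl]prop-2-en-1-ol | CC1=CC[C@H](CC1)C(=C)CO | intermediate
5 | TBDPS ether of 4 | CC1=CC[C@H](CC1)C(=C)CO[Si](c2ccccc2)(c3ccccc3)C(C)(C)C | intermediate
6 | (3S)-3-[3-(TBDPS-oxy)prop-1-en-2-yl]-6-oxoheptanal | O=CC[C@H](CCC(C)=O)C(=C)CO[Si](c1ccccc1)(c1ccccc1)C(C)(C)C | intermediate
7 | (5S)-7,7-dimethoxy-5-[3-(TBDPS-oxy)prop-1-en-2-yl]heptan-2-one | COC(OC)C[C@H](CCC(C)=O)C(=C)CO[Si](c1ccccc1)(c1ccccc1)C(C)(C)C | intermediate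
8 | triethyl phosphonoacetate | CCOC(=O)CP(=O)(OCC)OCC | starting material
9 | sodium salt of 8 | CCOC(=O)[CH-]P(=O)(OCC)OCC.[Na+] | intermediate
10 | ethyl (2E,6S)-8,8-dimethoxy-3-methyl-6-[3-(TBDPS-oxy)prop-1-en-2-yl]oct-2-enoate | CCOC(=O)/C=C(\C)CC[C@@H](CC(OC)OC)C(=C)CO[Si](c1ccccc1)(c1ccccc1)C(C)(C)C | intermediate
11 | (2E,6S)-8,8-dimethoxy-3-methyl-6-[3-(TBDPS-oxy)prop-1-en-2-yl]oct-2-en-1-ol | OC/C=C(\C)CC[C@@H](CC(OC)OC)C(=C)CO[Si](c1ccccc1)(c1ccccc1)C(C)(C)C | intermediate
12 | (1S,11S,12S)-epoxy alcohol, [(2S,3S)-3-{(3S)-5,5-dimethoxy-3-[3-(TBDPS-oxy)prop-1-en-2-yl]pentyl}-3-methyloxiran-2-yl]methanol | OC[C@@H]1O[C@@]1(C)CC[C@@H](CC(OC)OC)C(=C)CO[Si](c2ccccc2)(c3ccccc3)C(C)(C)C | intermediate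
13 | chloromethyl oxirane from 12 (1S,11R,12S by CIP, same spatial arrangement) | ClC[C@@H]1O[C@@]1(C)CC[C@@H](CC(OC)OC)C(=C)CO[Si](c2ccccc2)(c3ccccc3)C(C)(C)C | intermediate
14 | dilithio alkynyl alkoxide (1S,12S) | [Li]C#C[C@@](C)(O[Li])CC[C@@H](CC(OC)OC)C(=C)CO[Si](c1ccccc1)(c1ccccc1)C(C)(C)C | intermediate
15 | (4S,7S)-9,9-dimethoxy-4-methyl-7-[3-(TBDPS-oxy)prop-1-en-2-yl]non-2-yn-4-ol | CC#C[C@@](C)(O)CC[C@@H](CC(OC)OC)C(=C)CO[Si](c1ccccc1)(c1ccccc1)C(C)(C)C | intermediate
16 | N-(α-methoxyalkyl)-2,6-lutidinium triflate of the C12 TES ether (C3 epimers) | CC#C[C@@](C)(O[Si](CC)(CC)CC)CC[C@@H](CC(OC)[n+]1c(C)cccc1C)C(=C)CO[Si](c2ccccc2)(c3ccccc3)C(C)(C)C.[O-]S(=O)(=O)C(F)(F)F | intermediate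
17 | (3S,6S)-6-methyl-3-[3-(TBDPS-oxy)prop-1-en-2-yl]-6-(triethylsilyloxy)non-7-ynal | CC#C[C@@](C)(O[Si](CC)(CC)CC)CC[C@@H](CC=O)C(=C)CO[Si](c1ccccc1)(c1ccccc1)C(C)(C)C | intermediate
18 | ethyl 2-[bis(2,2,2-trifluoroethoxy)phosphoryl]propanoate | CCOC(=O)C(C)P(=O)(OCC(F)(F)F)OCC(F)(F)F | starting material
19 | potassium salt of 18 | CCOC(=O)[C-](C)P(=O)(OCC(F)(F)F)OCC(F)(F)F.[K+] | intermediate
20 | ethyl (2Z,5S,8S)-2,8-dimethyl-5-[3-(TBDPS-oxy)prop-1-en-2-yl]-8-(triethylsilyloxy)undec-2-en-9-ynoate | CCOC(=O)/C(C)=C\C[C@H](CC[C@](C)(O[Si](CC)(CC)CC)C#CC)C(=C)CO[Si](c1ccccc1)(c1ccccc1)C(C)(C)C | intermediate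
21 | (2Z,5S,8S)-allylic alcohol from 20 | OC/C(C)=C\C[C@H](CC[C@](C)(O[Si](CC)(CC)CC)C#CC)C(=C)CO[Si](c1ccccc1)(c1ccccc1)C(C)(C)C | intermediate
22 | (1S,3R,4S,12S)-epoxy alcohol (C5–OH, cis C2/C5 oxirane) | OC[C@]1(C)O[C@@H]1C[C@H](CC[C@](C)(O[Si](CC)(CC)CC)C#CC)C(=C)CO[Si](c2ccccc2)(c3ccccc3)C(C)(C)C | intermediate
23 | epoxy iodide from 22 (1S,3R,4R,12S by CIP, same spatial arrangement) | IC[C@]1(C)O[C@@H]1C[C@H](CC[C@](C)(O[Si](CC)(CC)CC)C#CC)C(=C)CO[Si](c2ccccc2)(c3ccccc3)C(C)(C)C | intermediate
24 | prenyl bromide | CC(C)=CCBr | starting material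
25 | prenyl phenyl sulfone | CC(C)=CCS(=O)(=O)c1ccccc1 | intermediate
26 | (E)-2-methyl-4-(phenylsulfonyl)but-2-en-1-ol | OC/C(C)=C/CS(=O)(=O)c1ccccc1 | intermediate
27 | (E)-(4-bromo-3-methylbut-2-en-1-yl) phenyl sulfone | BrC/C(C)=C/CS(=O)(=O)c1ccccc1 | intermediate
28 | 1-propynylmagnesium bromide | CC#C[Mg]Br | starting material
29 | 1-propynylcopper(I) | CC#C[Cu] | intermediate
30 | (E)-(3-methylhept-2-en-5-yn-1-yl) phenyl sulfone | CC#CC/C(C)=C/CS(=O)(=O)c1ccccc1 | intermediate
31 | α-lithio derivative of 30 | CC#CC/C(C)=C/C([Li])S(=O)(=O)c1ccccc1 | intermediate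
32 | C6-phenylsulfonyl seco diyne (1S,3R,4S,7E,12S; C6 epimers) | CC#CC/C(C)=C/C(C[C@]1(C)O[C@@H]1C[C@H](CC[C@](C)(O[Si](CC)(CC)CC)C#CC)C(=C)CO[Si](c2ccccc2)(c3ccccc3)C(C)(C)C)S(=O)(=O)c4ccccc4 | intermediate
33 | seco diyne (1S,3R,4S,7E,12S), C12–OTES, C17–OTBDPS | CC#CC/C(C)=C/CC[C@]1(C)O[C@@H]1C[C@H](CC[C@](C)(O[Si](CC)(CC)CC)C#CC)C(=C)CO[Si](c2ccccc2)(c3ccccc3)C(C)(C)C | intermediate
34 | 14-membered cycloalkyne (C10≡C11; 1S,3R,4S,7E,12S), C12–OTES, C17–OTBDPS | C=C(CO[Si](c3ccccc3)(c4ccccc4)C(C)(C)C)[C@H]1CC[C@](C)(O[Si](CC)(CC)CC)C#CC/C(C)=C/CC[C@]2(C)O[C@@H]2C1 | intermediate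
35 | cycloalkyne diol | C=C(CO)[C@H]1CC[C@](C)(O)C#CC/C(C)=C/CC[C@]2(C)O[C@@H]2C1 | intermediate
36 | (10Z)-11-(tributylstannyl) alkene diol | C=C(CO)[C@H]1CC[C@](C)(O)/C([Sn](CCCC)(CCCC)CCCC)=C/C/C(C)=C/CC[C@]2(C)O[C@@H]2C1 | intermediate
37 | (10Z)-11-acetoxy enol ester | C=C(CO)[C@H]1CC[C@](C)(O)/C(OC(C)=O)=C/C/C(C)=C/CC[C@]2(C)O[C@@H]2C1 | intermediate
38 | C11 ketone C12 acetate | C=C(CO)[C@H]1CC[C@](C)(OC(C)=O)C(=O)CC/C(C)=C/CC[C@]2(C)O[C@@H]2C1 | intermediate
39 | C11 ketone, C12–OH, C17–OH | C=C(CO)[C@H]1CC[C@](C)(O)C(=O)CC/C(C)=C/CC[C@]2(C)O[C@@H]2C1 | intermediate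
40 | C17 enal | C=C(C=O)[C@H]1CC[C@](C)(O)C(=O)CC/C(C)=C/CC[C@]2(C)O[C@@H]2C1 | intermediate
41 | C17 acrylic acid | C=C(C(=O)O)[C@H]1CC[C@](C)(O)C(=O)CC/C(C)=C/CC[C@]2(C)O[C@@H]2C1 | intermediate
42 | CNP0154954.4, methyl ester (1S,3R,4S,7E,12S) | C=C(C(=O)OC)[C@H]1CC[C@](C)(O)C(=O)CC/C(C)=C/CC[C@]2(C)O[C@@H]2C1 | target

## Step count and risks

- Total step count: 26
- Longest linear sequence: 22 (steps 1–13 and 18–26)

Steps most likely to fail:

1. **Step 20.** The alkyne next to the fully substituted C12 may engage the alkylidyne slowly. The unhindered terminus then builds up open-chain or cyclic oligomers, and ring strain may hold the equilibrium away from the monomeric ring.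
   - Fallback: the C10≡C11 bond is formed intermolecularly at high concentration and the ring is closed at C5–C6 instead.
   - It sets out from iodide 23 and sulfone 30. Alkyne cross-metathesis (same molybdenum alkylidyne, 30 in excess, 5 Å MS, toluene) should give the open-chain iodo sulfone F1.
   - Slow addition of F1 to LiHMDS in THF–DMPU at high dilution should close the 14-membered ring by intramolecular sulfone alkylation, giving the macrocyclic C6 sulfone F2.
   - PdCl2(dppp)/LiEt3BH then removes the sulfonyl group, and the route is rejoined at 34.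

2. **Step 18.** Displacement at C5, next to the fully substituted C4, by a bulky carbanion may be slow. Proton transfer from the product to unreacted carbanion could then lead to attack of the C6 anion on the oxirane.
   - Fallback: the chain is grown linearly with a small nucleophile and no sulfone. It sets out from 23.
   - Lithioacetonitrile (MeCN, n-BuLi, THF, −78 °C) should give the nitrile F3, and DIBAL-H with hydrolytic work-up the C7 aldehyde F4.
   - A Wittig reaction with Ph3P=C(CH3)CO2Et should give the E-enoate F5, and DIBAL-H the C9 allylic alcohol F6.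
   - CBr4/PPh3 should give the allylic bromide F7, and coupling with 1-propynylcopper 29 (from 28) rejoins the route at 33. Step 19 is by-passed as well.

3. **Step 23.** Protodestannation may compete with Sn→Cu transfer at the alkenyl carbon flanked by the quaternary C12, and the acyl shift may stall.
   - Fallback: the alkyne is hydrated through a carbonate tether instead of a C–metal bond. It sets out from diol 35.
   - Silver-catalysed carboxylative cyclisation (AgOAc, DBU, CO2, toluene, rt) should proceed as a 5-exo attack of the C12 carbonate oxygen on C11 and give the Z-alkylidene cyclic carbonate F8.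
   - LiOH in THF–H2O hydrolyses F8 with loss of CO2, and the route is rejoined at 39. Steps 22 and 23 are both by-passed.

## Further compounds

F1 | step 20 | open-chain iodo sulfone with C10≡C11 in place | IC[C@]1(C)O[C@@H]1C[C@H](CC[C@](C)(O[Si](CC)(CC)CC)C#CC/C(C)=C/CS(=O)(=O)c4ccccc4)C(=C)CO[Si](c2ccccc2)(c3ccccc3)C(C)(C)C
F2 | step 20 | macrocyclic C6 phenyl sulfone (C6 epimers) | C=C(CO[Si](c3ccccc3)(c4ccccc4)C(C)(C)C)[C@H]1CC[C@](C)(O[Si](CC)(CC)CC)C#CC/C(C)=C/C(S(=O)(=O)c5ccccc5)C[C@]2(C)O[C@@H]2C1
F3 | step 18 | C7 nitrile | N#CCC[C@]1(C)O[C@@H]1C[C@H](CC[C@](C)(O[Si](CC)(CC)CC)C#CC)C(=C)CO[Si](c2ccccc2)(c3ccccc3)C(C)(C)C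
F4 | step 18 | C7 aldehyde | O=CCC[C@]1(C)O[C@@H]1C[C@H](CC[C@](C)(O[Si](CC)(CC)CC)C#CC)C(=C)CO[Si](c2ccccc2)(c3ccccc3)C(C)(C)C
F5 | step 18 | ethyl (7E)-enoate (C9 ester) | CCOC(=O)/C(C)=C/CC[C@]1(C)O[C@@H]1C[C@H](CC[C@](C)(O[Si](CC)(CC)CC)C#CC)C(=C)CO[Si](c2ccccc2)(c3ccccc3)C(C)(C)C
F6 | step 18 | (7E)-C9 allylic alcohol | OC/C(C)=C/CC[C@]1(C)O[C@@H]1C[C@H](CC[C@](C)(O[Si](CC)(CC)CC)C#CC)C(=C)CO[Si](c2ccccc2)(c3ccccc3)C(C)(C)C
F7 | step 18 | (7E)-C9 allylic bromide | BrC/C(C)=C/CC[C@]1(C)O[C@@H]1C[C@H](CC[C@](C)(O[Si](CC)(CC)CC)C#CC)C(=C)CO[Si](c2ccccc2)(c3ccccc3)C(C)(C)C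
F8 | step 23 | (10Z)-alkylidene cyclic carbonate across C11/C12 | C=C(CO)[C@H]1CC[C@]3(C)OC(=O)O/C3=C\C/C(C)=C/CC[C@]2(C)O[C@@H]2C1
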